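A small charge of Z, 5.0 mM in larch and in oak, begins the chains. I count the length as [Q] at the end over [Z] charged, taking each Z as one chain begun, which is a guess the runs cannot check.

| flask | J | Z | remark | time |
|---|---|---|---|---|
| Saturday's | 0.15 M | 5 mM | run made earlier |  |
| Wednesday's | 0.39 M | 5 mM | run made earlier |  |
| larch | 0.10 M | 5.0 mM |  | 30 h |
| oak | 0.30 M | 5.0 mM |  | 30 h |

| run | time / h | Q / % | J / % |
|---|---|---|---|
| Saturday's | 5.00 | 80.2 | 7.3 |
| Saturday's | 10.0 | 82.6 | 4.6 |
| Saturday's | 15.0 | 80.2 | 4.2 |
| Saturday's | 20.0 | 79.1 | 3.5 |
| Saturday's | 25.0 | 76.6 | 4.6 |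
| Saturday's | 30.0 | 77.7 | 4.1 |
| Wednesday's | 5.00 | 81.3 | 7.9 |
| Wednesday's | 10.0 | 86.2 | 1.1 |
| Wednesday's | 15.0 | 83.7 | 1.1 |
| Wednesday's | 20.0 | 85.1 | 0 |
| Wednesday's | 25.0 | 84.6 | 1.3 |
| Wednesday's | 30.0 | 83.7 | 1.4 |

(standard deviation of a reading: 1 percentage point)

- which of the two ends with the longer chains by the average number of monomer units in a chain (chains begun, living or dead) ("neither" if they lie within 10 %) (larch / oak / neither)
- average number of monomer units in a chain (chains begun, living or dead) at the end, larch
- average number of monomer units in a chain (chains begun, living or dead) at the end, oak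

- the average divides the monomer in chains by the number of chains begun, living and dead together
- the numbers in the tables scatter with a standard deviation of 1 percentage point
- candidate steps: J -> L; J + Z -> D + Q; Q + D -> J + D; J + D -> Q + D
- the earlier runs do not show the number of chains; that part of a forecast is a guess

So I need [Q] at the end, and I read the tables at both ends of a run. Over the last 4 readings, J averages 4.10 % of the charge in Saturday's run and 0.950 % in Wednesday's. As concentrations these are 6.15 mM and 3.71 mM, a gap that a scatter of 1 percentage point can cover at these charges. As a ratio, the two percentages stand further apart than the two concentrations, so I take one level in concentration for both runs, 4.93 mM. I call it the floor, the [J] at which D adds J as fast as it returns it from Q; this is the equilibrium monomer concentration.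

What Q and J leave of the charge is L. At 10.0 h that is 12.8 % in Saturday's run and 12.7 % in Wednesday's, so the early loss scales with the charge. From there to 30.0 h, L grows by 0.405 mM h⁻¹ and 0.429 mM h⁻¹, so the late loss follows the floor, not the charge.

Joining the ends, [Q] is the charge less 12.7 %, less the floor, less 0.417 mM h⁻¹ over the last 20.0 h. Over [Z] this gives 14.8 for larch and 49.7 for oak, so oak's chains are longer.

The forecast, “Assuming all 5 mM of Z starts chains”, gives 15 and 50, with oak longer.

The flask gives 14.3 for larch and 49.6 for oak, with oak longer.

    J → L (k = 2.00 × 10⁻⁵ s⁻¹)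
    J + Z → D + Q (k = 0.0380 M⁻¹ s⁻¹)
    Q + D → J + D, rate k3*[D] as long as [Q] is above zero (k = 1.90 × 10⁻⁴ s⁻¹)
    J + D → Q + D, rate k4*[D]*[J] (k = 0.0300 M⁻¹ s⁻¹)

Larch ends with J at 5.6 % of its charge, against 4.93 % from the floor, and oak with 1.9 %, against 1.64 %. In larch at 30.0 h, J passes into Q 7.5 times as fast as into L, while Q is made at 0.882 of the rate at which it is used up, and Q falls from 77.4 % at 15.0 h to 71.4 % at 30.0 h. The neighbouring flask, larch with 0.025 M of J, ends with J at 22 %, against 19.7 % from the floor, and its chains average 1.07.

All runs come from a simulation with made-up constants; scatter was added.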